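**Retrosynthetic overview**

1. Numbering (labdane-type): ring B = carbocycle C5–C6–C7–C8–C9–C10; ring C = tetrahydropyran O–C8–C9–C11–C12–C13; C1–C2 = CH2CO2H arm on C10; C3–C4 = CMe2CO2Me arm on C5.
2. Ring C last: the C13–vinyl bond by axial addition to the cyclic oxocarbenium ion of a C8-hydroxy C13-methyl ketone; the C8–O bond by hydration of a C8 exocyclic methylene on ring B.
3. Ring B by the C5–C6 bond: C5 lies β to the ester carbonyl C3 across the quaternary C4, so C5–C6 is a radical conjugate-addition retron and the second methyl on C4 is the radical terminus. Anodic decarboxylation (Kolbe) of acid 14 makes the C6 radical, closes ring B and caps C4 with a methyl from acetic acid.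
4. Acid 14 from (S)-carvone used as a temporary ring: two enolate alkylations set C10 from the bought C9 centre; the isopropenyl group becomes C8(=CH2)–C7–C6–CO2H (allylic oxidation, Johnson–Claisen); glycol cleavage of the former enone bond C5–C13 releases aldehyde C5 (then the 2-methylacrylate) and the C13 methyl ketone.
5. Order of ring formation: ring B (step 9), then ring C (step 12). C9 is bought; C10, C5, C8 and C13 are relayed by substrate control.

Key step: step 9

Step 1
Reactants: 1 (S)-(+)-carvone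
Product: 3 tert-butyl 2-[(6S)-3-methyl-2-oxo-6-(prop-1-en-2-yl)cyclohex-3-en-1-yl]acetate, via lithium dienolate 2 (not isolated)
Conditions: LiN(iPr)2, THF, −78 °C; then BrCH2CO2tBu, −78 to −30 °C
Reagents that add atoms: tert-butyl bromoacetate CC(C)(C)OC(=O)CBr
Why: Kinetic deprotonation of the cross-conjugated enone at C6 (the future C10) and SN2 enolate alkylation should install the acetate arm; the configuration of the new centre does not matter because it is planarised again in step 2.

Step 2
Reactants: 3 tert-butyl 2-[(6S)-3-methyl-2-oxo-6-(prop-1-en-2-yl)cyclohex-3-en-1-yl]acetate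
Product: 5 tert-butyl 2-[(1S,6R)-1,3-dimethyl-2-oxo-6-(prop-1-en-2-yl)cyclohex-3-en-1-yl]acetate, via lithium enolate 4 (not isolated)
Conditions: LiN(iPr)2, THF/DMPU, −78 °C; then MeI, −78 to 0 °C
Reagents that add atoms: iodomethane CI
Why: Enolate alkylation of the more acidic ketone α-position should place the methyl anti to the neighbouring isopropenyl group, which sets the quaternary centre C10 (methyl trans, acetate arm cis to isopropenyl) by substrate control from the carvone stereocentre.

Step 3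
Reactants: 5 tert-butyl 2-[(1S,6R)-1,3-dimethyl-2-oxo-6-(prop-1-en-2-yl)cyclohex-3-en-1-yl]acetate
Product: 6 tert-butyl 2-[(1S,6R)-6-(3-hydroxyprop-1-en-2-yl)-1,3-dimethyl-2-oxocyclohex-3-en-1-yl]acetate
Conditions: SeO2 (cat.), t-BuOOH, CH2Cl2, 0 °C to rt
Reagents that add atoms: tert-butyl hydroperoxide CC(C)(C)OO
Why: Riley allylic oxidation (ene reaction, then [2,3]-sigmatropic shift) should hydroxylate the methyl of the electron-rich 1,1-disubstituted alkene in preference to the electron-poor enone alkene.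

Step 4
Reactants: 6 tert-butyl 2-[(1S,6R)-6-(3-hydroxyprop-1-en-2-yl)-1,3-dimethyl-2-oxocyclohex-3-en-1-yl]acetate
Product: 8 methyl 4-[(1R,6S)-6-(2-tert-butoxy-2-oxoethyl)-4,6-dimethyl-5-oxocyclohex-3-en-1-yl]pent-4-enoate, via ketene acetal 7 (not isolated)
Conditions: MeC(OMe)3, EtCO2H (cat.), toluene, 110 °C
Reagents that add atoms: trimethyl orthoacetate CC(OC)(OC)OC
Why: Johnson–Claisen rearrangement of the 2-substituted allylic alcohol should deliver the CH2CO2Me unit to the former methylene carbon and regenerate a 1,1-disubstituted alkene, giving the C7–C6 chain and the C8 exocyclic methylene without touching a stereocentre.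

Step 5
Reactants: 8 methyl 4-[(1R,6S)-6-(2-tert-butoxy-2-oxoethyl)-4,6-dimethyl-5-oxocyclohex-3-en-1-yl]pent-4-enoate
Product: 10 methyl 4-[(1R,2S)-2-(2-tert-butoxy-2-oxoethyl)-4-hydroxy-2,4-dimethyl-3-oxocyclohexyl]pent-4-enoate, via lithium enolate 9 (not isolated)
Conditions: Li[HB(sBu)3], THF, −78 °C; then 2-(phenylsulfonyl)-3-phenyloxaziridine, −78 to −20 °C; H2O
Reagents that add atoms: 2-(phenylsulfonyl)-3-phenyloxaziridine O=S(=O)(c1ccccc1)N1OC1c1ccccc1
Why: Conjugate reduction of the β-unsubstituted enone by the bulky hydride should give the enolate regiospecifically, and Davis oxidation of that enolate should hydroxylate the α-carbon (future C13, formed as an inconsequential epimer mixture), arming the C5–C13 bond for cleavage.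

Step 6
Reactants: 10 methyl 4-[(1R,2S)-2-(2-tert-butoxy-2-oxoethyl)-4-hydroxy-2,4-dimethyl-3-oxocyclohexyl]pent-4-enoate
Product: 12 1-tert-butyl 8-methyl (3S,4R)-3-formyl-3-methyl-5-methylidene-4-(3-oxobutyl)octanedioate, via diol 11 (not isolated)
Conditions: NaBH4, MeOH, 0 °C to rt; then NaIO4, THF/H2O, 0 °C to rt
Reagents that add atoms: none
Why: Borohydride reduction of the α-hydroxy ketone and Malaprade glycol cleavage should open the temporary ring to the C5 aldehyde on the quaternary carbon and the C13 methyl ketone, the bulky tert-butyl ester resisting lactonisation onto the transient C5 hydroxyl.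

Step 7
Reactants: 12 1-tert-butyl 8-methyl (3S,4R)-3-formyl-3-methyl-5-methylidene-4-(3-oxobutyl)octanedioate
Product: 13 1-tert-butyl 8-methyl (3R,4R)-3-[(1E)-3-methoxy-2-methyl-3-oxoprop-1-en-1-yl]-3-methyl-5-methylidene-4-(3-oxobutyl)octanedioate
Conditions: (MeO)2P(O)CH(CH3)CO2Me, LiCl, DBU, MeCN, 0 °C to rt
Reagents that add atoms: trimethyl 2-phosphonopropionate COC(=O)C(C)P(=O)(OC)OC
Why: Horner–Wadsworth–Emmons olefination under Masamune–Roush conditions should convert the aldehyde, and not the ketone, into the 2-methylacrylate acceptor; the alkene geometry is inconsequential because C4 becomes a non-stereogenic quaternary carbon in step 9.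

Step 8
Reactants: 13 1-tert-butyl 8-methyl (3R,4R)-3-[(1E)-3-methoxy-2-methyl-3-oxoprop-1-en-1-yl]-3-methyl-5-methylidene-4-(3-oxobutyl)octanedioate
Product: 14 (5R,6R)-8-tert-butoxy-6-[(1E)-3-methoxy-2-methyl-3-oxoprop-1-en-1-yl]-6-methyl-4-methylidene-8-oxo-5-(3-oxobutyl)octanoic acid
Conditions: LiOH, THF/MeOH/H2O, 0 °C; then aq. HCl to pH 3
Reagents that add atoms: lithium hydroxide [Li+].[OH-]
Why: Saponification should be selective for the unhindered primary methyl ester over the tert-butyl ester and the α-branched conjugated methyl ester.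

Step 9
Reactants: 14 (5R,6R)-8-tert-butoxy-6-[(1E)-3-methoxy-2-methyl-3-oxoprop-1-en-1-yl]-6-methyl-4-methylidene-8-oxo-5-(3-oxobutyl)octanoic acid
Product: 15 methyl 2-[(1S,2S,3R)-2-(2-tert-butoxy-2-oxoethyl)-2-methyl-4-methylidene-3-(3-oxobutyl)cyclohexyl]-2-methylpropanoate
Conditions: AcOH (20 equiv), KOH (cat.), MeOH, Pt anode, Pt cathode, undivided cell, constant current, 10–15 °C
Reagents that add atoms: acetic acid CC(=O)O
Why: Anodic oxidation of the carboxylate of 14 and loss of CO2 should give the primary C6 radical, which adds to C5 of the tethered 2-methylacrylate; the resulting tertiary α-ester radical at C4 should then couple with a methyl radical formed at the same anode from the excess acetate, so ring closure and the C4 quaternary carbon arise in one operation. The closest known reaction type is the mixed Kolbe electrolysis in its tandem form, radical cyclisation of an unsaturated acid followed by heterocoupling with the co-acid radical. Ring B is closed in the 6-exo-trig mode through the C5–C6 bond. The new stereocentre C5 is controlled by C9 and C10 through a chair-like transition state with the C9 oxobutyl chain, the C10 CH2CO2tBu arm and the acrylate carbon C4 equatorial and the C10 methyl axial, which puts H5 axial and anti to that methyl. The step needs cyclisation to outrun coupling of the uncyclised C6 radical and needs coupling rather than disproportionation at C4; the polarity match of the nucleophilic alkyl radical with the electron-poor alkene, a moderate current density and the large excess of acetic acid are relied on for this. The C8 alkene, the ketone and the esters should not be oxidised at the carboxylate-covered anode.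

Step 10
Reactants: 15 methyl 2-[(1S,2S,3R)-2-(2-tert-butoxy-2-oxoethyl)-2-methyl-4-methylidene-3-(3-oxobutyl)cyclohexyl]-2-methylpropanoate
Product: 17 2-[(1S,2R,6S)-6-(1-methoxy-2-methyl-1-oxopropan-2-yl)-1-methyl-3-methylidene-2-(3-oxobutyl)cyclohexyl]acetic acid, via trimethylsilyl ester 16 (not isolated)
Conditions: Me3SiOTf, 2,6-lutidine, CH2Cl2, 0 °C; then H2O/MeOH
Reagents that add atoms: none
Why: Silyl triflate-mediated tert-butyl ester cleavage (loss of isobutene, then hydrolysis of the silyl ester) should free the C2 acid without protonating the exocyclic alkene.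

Step 11
Reactants: 17 2-[(1S,2R,6S)-6-(1-methoxy-2-methyl-1-oxopropan-2-yl)-1-methyl-3-methylidene-2-(3-oxobutyl)cyclohexyl]acetic acid
Product: 18 2-[(1R,2S,3S,6S)-3-hydroxy-6-(1-methoxy-2-methyl-1-oxopropan-2-yl)-1,3-dimethyl-2-(3-oxobutyl)cyclohexyl]acetic acid
Conditions: Mn(dpm)3 (cat.), PhSiH3, O2 (1 atm), iPrOH/CH2Cl2, 0 °C to rt
Reagents that add atoms: dioxygen O=O
Why: Mukaiyama hydration (hydrogen-atom transfer to the 1,1-disubstituted alkene, capture of the tertiary C8 radical by O2, reduction) should give the tertiary alcohol, with O2 approaching the equatorial face opposite the axial C10 methyl so that the new C8 methyl is axial.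

Step 12
Reactants: 18 2-[(1R,2S,3S,6S)-3-hydroxy-6-(1-methoxy-2-methyl-1-oxopropan-2-yl)-1,3-dimethyl-2-(3-oxobutyl)cyclohexyl]acetic acid
Product: 21 2-[(2R,4aS,5R,6S,8aS)-2-ethenyl-6-(1-methoxy-2-methyl-1-oxopropan-2-yl)-2,5,8a-trimethyloctahydro-2H-chromen-5-yl]acetic acid, via hemiketal 19 (not isolated), via oxocarbenium ion 20 (not isolated)
Conditions: K[CH2=CHBF3], BF3·OEt2, CH2Cl2/MeCN, −40 to 0 °C
Reagents that add atoms: potassium vinyltrifluoroborate C=C[B-](F)(F)F.[K+]
Why: Lewis-acid ionisation of the hemiketal and addition of the alkenyltrifluoroborate to the cyclic oxocarbenium ion (C-glycosylation type) should close ring C and set C13 by axial attack on the chair-like ring that is trans-fused to ring B, giving vinyl axial and methyl equatorial, the arrangement that should also be the more stable one.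

**Compound list**

1 | (S)-(+)-carvone, (5S)-2-methyl-5-(prop-1-en-2-yl)cyclohex-2-en-1-one | CC1=CC[C@H](C(C)=C)CC1=O | starting material
2 | lithium dienolate of carvone | CC1=CC[C@H](C(C)=C)C=C1[O-].[Li+] | intermediate
3 | tert-butyl 2-[(6S)-3-methyl-2-oxo-6-(prop-1-en-2-yl)cyclohex-3-en-1-yl]acetate (C1 epimers) | CC1=CC[C@H](C(C)=C)C(CC(=O)OC(C)(C)C)C1=O | intermediate
4 | lithium enolate of 3 | CC1=CC[C@H](C(C)=C)C(CC(=O)OC(C)(C)C)=C1[O-].[Li+] | intermediate
5 | tert-butyl 2-[(1S,6R)-1,3-dimethyl-2-oxo-6-(prop-1-en-2-yl)cyclohex-3-en-1-yl]acetate | CC1=CC[C@H](C(C)=C)[C@](C)(CC(=O)OC(C)(C)C)C1=O | intermediate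
6 | tert-butyl 2-[(1S,6R)-6-(3-hydroxyprop-1-en-2-yl)-1,3-dimethyl-2-oxocyclohex-3-en-1-yl]acetate | CC1=CC[C@H](C(=C)CO)[C@](C)(CC(=O)OC(C)(C)C)C1=O | intermediate
7 | mixed methyl ketene acetal of 6 | CC1=CC[C@H](C(=C)COC(=C)OC)[C@](C)(CC(=O)OC(C)(C)C)C1=O | intermediate
8 | methyl 4-[(1R,6S)-6-(2-tert-butoxy-2-oxoethyl)-4,6-dimethyl-5-oxocyclohex-3-en-1-yl]pent-4-enoate | CC1=CC[C@H](C(=C)CCC(=O)OC)[C@](C)(CC(=O)OC(C)(C)C)C1=O | intermediate
9 | lithium enolate from conjugate reduction of 8 | CC=1CC[C@H](C(=C)CCC(=O)OC)[C@](C)(CC(=O)OC(C)(C)C)C=1[O-].[Li+] | intermediate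
10 | methyl 4-[(1R,2S)-2-(2-tert-butoxy-2-oxoethyl)-4-hydroxy-2,4-dimethyl-3-oxocyclohexyl]pent-4-enoate (C4 epimers) | CC1(O)CC[C@H](C(=C)CCC(=O)OC)[C@](C)(CC(=O)OC(C)(C)C)C1=O | intermediate
11 | diol from reduction of 10 (epimers at the two carbinol carbons) | CC1(O)CC[C@H](C(=C)CCC(=O)OC)[C@](C)(CC(=O)OC(C)(C)C)C1O | intermediate
12 | 1-tert-butyl 8-methyl (3S,4R)-3-formyl-3-methyl-5-methylidene-4-(3-oxobutyl)octanedioate | CC(=O)CC[C@H](C(=C)CCC(=O)OC)[C@](C)(CC(=O)OC(C)(C)C)C=O | intermediate
13 | 1-tert-butyl 8-methyl (3R,4R)-3-[(1E)-3-methoxy-2-methyl-3-oxoprop-1-en-1-yl]-3-methyl-5-methylidene-4-(3-oxobutyl)octanedioate | CC(=O)CC[C@H](C(=C)CCC(=O)OC)[C@](C)(CC(=O)OC(C)(C)C)/C=C(\C)C(=O)OC | intermediate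
14 | (5R,6R)-8-tert-butoxy-6-[(1E)-3-methoxy-2-methyl-3-oxoprop-1-en-1-yl]-6-methyl-4-methylidene-8-oxo-5-(3-oxobutyl)octanoic acid | CC(=O)CC[C@H](C(=C)CCC(=O)O)[C@](C)(CC(=O)OC(C)(C)C)/C=C(\C)C(=O)OC | intermediate
15 | methyl 2-[(1S,2S,3R)-2-(2-tert-butoxy-2-oxoethyl)-2-methyl-4-methylidene-3-(3-oxobutyl)cyclohexyl]-2-methylpropanoate | CC(=O)CC[C@H]1[C@](C)(CC(=O)OC(C)(C)C)[C@@H](C(C)(C)C(=O)OC)CCC1=C | intermediate
16 | trimethylsilyl ester of 17 | CC(=O)CC[C@H]1[C@](C)(CC(=O)O[Si](C)(C)C)[C@@H](C(C)(C)C(=O)OC)CCC1=C | intermediate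
17 | 2-[(1S,2R,6S)-6-(1-methoxy-2-methyl-1-oxopropan-2-yl)-1-methyl-3-methylidene-2-(3-oxobutyl)cyclohexyl]acetic acid | CC(=O)CC[C@H]1[C@](C)(CC(=O)O)[C@@H](C(C)(C)C(=O)OC)CCC1=C | intermediate
18 | 2-[(1R,2S,3S,6S)-3-hydroxy-6-(1-methoxy-2-methyl-1-oxopropan-2-yl)-1,3-dimethyl-2-(3-oxobutyl)cyclohexyl]acetic acid | CC(=O)CC[C@H]1[C@](C)(CC(=O)O)[C@@H](C(C)(C)C(=O)OC)CC[C@]1(C)O | intermediate
19 | 2-[(4aS,5R,6S,8aS)-2-hydroxy-6-(1-methoxy-2-methyl-1-oxopropan-2-yl)-2,5,8a-trimethyloctahydro-2H-chromen-5-yl]acetic acid (C2 anomers) | CC1(O)CC[C@H]2[C@](C)(CC(=O)O)[C@@H](C(C)(C)C(=O)OC)CC[C@]2(C)O1 | intermediate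
20 | cyclic oxocarbenium ion from 19 | CC=1CC[C@H]2[C@](C)(CC(=O)O)[C@@H](C(C)(C)C(=O)OC)CC[C@]2(C)[O+]=1 | intermediate
21 | 2-[(2R,4aS,5R,6S,8aS)-2-ethenyl-6-(1-methoxy-2-methyl-1-oxopropan-2-yl)-2,5,8a-trimethyloctahydro-2H-chromen-5-yl]acetic acid | C=C[C@@]1(C)CC[C@H]2[C@](C)(CC(=O)O)[C@@H](C(C)(C)C(=O)OC)CC[C@]2(C)O1 | target

**Step count and risk**

Total step count: 12. Longest linear sequence: 12 steps from 1.

Step 9. Capping of the uncyclised C6 radical by a methyl radical may outrun the 6-exo cyclisation, and the tertiary C4 radical may disproportionate instead of coupling. The fallback separates cyclisation from methylation and sets out from 14. A photoredox decarboxylative Giese cyclisation (4CzIPN, Cs2CO3, DMF, blue light) should give methyl 2-[2-(2-tert-butoxy-2-oxoethyl)-2-methyl-4-methylidene-3-(3-oxobutyl)cyclohexyl]propanoate F1. Me3SiOTf/2,6-lutidine then frees the corresponding acetic acid F2, and ethylene glycol with pyridinium tosylate masks the ketone as the dioxolane acid F3. The dianion of F3 (carboxylate plus ester enolate, LiN(iPr)2 in excess, then MeI) should be methylated only at C4 to give the gem-dimethyl dioxolane acid F4, because the carboxylate shields the CH2 next to it from deprotonation. Aqueous HCl in acetone removes the dioxolane and the route is rejoined at 17.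

Step 12. The unsubstituted vinyl nucleophile may add too slowly to the hindered tertiary oxocarbenium ion, so that proton loss to an enol ether takes over. The fallback sets out from 18 and uses the more nucleophilic, slimmer alkyne. BF3·OEt2 with K[Me3SiC≡CBF3] should give the axial C13 (trimethylsilyl)ethynyl ether F5; K2CO3 in MeOH gives the C13 ethynyl ether F6; semihydrogenation (H2, Pd/CaCO3 poisoned with Pb(OAc)2, quinoline) comes back to the route at 21.

Step 3. Allylic oxidation may over-oxidise to the enal or attack the allylic positions of the enone. The fallback sets out from 5. Ene-type chlorination with Ca(OCl)2 and CO2 in CH2Cl2/H2O should give the allylic chloride tert-butyl 2-[6-(3-chloroprop-1-en-2-yl)-1,3-dimethyl-2-oxocyclohex-3-en-1-yl]acetate F7; displacement with KOAc in DMF gives the allylic acetate F8; methanolysis (K2CO3, MeOH) comes back to the route at 6.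

Further compounds
F1 | step 9 | methyl 2-[2-(2-tert-butoxy-2-oxoethyl)-2-methyl-4-methylidene-3-(3-oxobutyl)cyclohexyl]propanoate (ring stereocentres as in 15) | CC(=O)CC[C@H]1[C@](C)(CC(=O)OC(C)(C)C)[C@@H](C(C)C(=O)OC)CCC1=C
F2 | step 9 | 2-[6-(1-methoxy-1-oxopropan-2-yl)-1-methyl-3-methylidene-2-(3-oxobutyl)cyclohexyl]acetic acid (ring stereocentres as in 17) | CC(=O)CC[C@H]1[C@](C)(CC(=O)O)[C@@H](C(C)C(=O)OC)CCC1=C
F3 | step 9 | dioxolane acid, ethylene ketal of F2 | CC1(OCCO1)CC[C@H]2[C@](C)(CC(=O)O)[C@@H](C(C)C(=O)OC)CCC2=C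
F4 | step 9 | gem-dimethyl dioxolane acid, ethylene ketal of 17 | CC1(OCCO1)CC[C@H]2[C@](C)(CC(=O)O)[C@@H](C(C)(C)C(=O)OC)CCC2=C
F5 | step 12 | C13 (trimethylsilyl)ethynyl analogue of 21 | C[Si](C)(C)C#C[C@@]1(C)CC[C@H]2[C@](C)(CC(=O)O)[C@@H](C(C)(C)C(=O)OC)CC[C@]2(C)O1
F6 | step 12 | C13 ethynyl analogue of 21 | C#C[C@@]1(C)CC[C@H]2[C@](C)(CC(=O)O)[C@@H](C(C)(C)C(=O)OC)CC[C@]2(C)O1
F7 | step 3 | tert-butyl 2-[6-(3-chloroprop-1-en-2-yl)-1,3-dimethyl-2-oxocyclohex-3-en-1-yl]acetate (stereocentres as in 5) | CC1=CC[C@H](C(=C)CCl)[C@](C)(CC(=O)OC(C)(C)C)C1=O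
F8 | step 3 | tert-butyl 2-[6-(3-acetoxyprop-1-en-2-yl)-1,3-dimethyl-2-oxocyclohex-3-en-1-yl]acetate (stereocentres as in 5) | CC1=CC[C@H](C(=C)COC(C)=O)[C@](C)(CC(=O)OC(C)(C)C)C1=O
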